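**Retrosynthetic overview**

- Feature: in the resorcinol dimethyl ether ring (C1 carries the 10-phenyldecyl chain, C3 and C5 carry OMe), the run C3–C4–C5–C6 with its meta-dimethoxy pattern is the diene unit of 1,3-dimethoxycyclohexa-1,3-diene, and C1–C2 can come from an alkyne.
- Last disconnection: C2–H ⇒ C2–CO2H ⇒ C2–CO2Me (protodecarboxylation, saponification); the ester is a removable activating and regiodirecting group.
- Key disconnection: ring bonds C1–C6 and C2–C3, by Diels–Alder addition of the diene to methyl 13-phenyltridec-2-ynoate followed by retro-Diels–Alder loss of ethylene (Alder–Rickert). This is the only ring formed; the terminal phenyl ring is bought.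
- Ynoate ⇒ 12-phenyldodec-1-yne + methyl chloroformate ⇒ (10-bromodecyl)benzene + acetylide ⇒ 1,10-dibromodecane + PhMgBr. Diene ⇒ Birch reduction of 1,3-dimethoxybenzene, then base conjugation.

Key step: step 6

Remark: the target is achiral. The only stereogenic atoms on the route are the two bridgeheads of the transient bicyclic cycloadduct of the key step, which forms as a racemate and loses both centres on aromatisation. Lithium acetylide–ethylenediamine complex is taken as a purchased starting material.

**Route**

Step 1
Reactants: 1 1,10-dibromodecane; 2 phenylmagnesium bromide
Product: 3 (10-bromodecyl)benzene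
Conditions: 1 (3 equiv), PhMgBr (1 equiv, slow addition), Li2CuCl4 (3 mol %), THF–NMP, 0 °C → rt; distillation
Reagents that add atoms: phenylmagnesium bromide (2), Br[Mg]c1ccccc1
Why: Copper-catalysed Kochi-type cross-coupling of an aryl Grignard reagent with a primary alkyl bromide, in which the three-fold excess of the symmetrical dibromide biases the statistics toward monoarylation and the product should separate from recovered 1 and from 1,10-diphenyldecane by distillation.

Step 2
Reactants: 3 (10-bromodecyl)benzene; 4 lithium acetylide–ethylenediamine complex
Product: 5 12-phenyldodec-1-yne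
Conditions: LiC≡CH·H2NCH2CH2NH2 (1.5 equiv), DMSO, 15 °C → rt
Reagents that add atoms: lithium acetylide–ethylenediamine complex (4), [Li]C#C.NCCN
Why: SN2 alkylation of acetylide by an unbranched primary bromide in a dipolar aprotic solvent, where elimination should be minor and the phenyl ring is inert.

Step 3
Reactants: 5 12-phenyldodec-1-yne; 6 methyl chloroformate
Product: 8 methyl 13-phenyltridec-2-ynoate, via lithium acetylide 7 (not isolated)
Conditions: n-BuLi (1.05 equiv), THF, −78 °C; then ClCO2Me (1.2 equiv), −78 → 0 °C
Reagents that add atoms: methyl chloroformate (6), COC(=O)Cl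
Why: Deprotonation of the terminal alkyne and C-acylation of the lithium acetylide by the chloroformate (standard alk-2-ynoate synthesis), the low temperature keeping the acetylide from adding to the product.

Step 4
Reactants: 9 1,3-dimethoxybenzene
Product: 10 1,5-dimethoxycyclohexa-1,4-diene
Conditions: Li (2.5 equiv), liq. NH3, THF, t-BuOH (2.5 equiv), −78 → −33 °C; MeOH, then H2O; base-washed work-up
Reagents that add atoms: none
Why: Birch reduction, in which protonation occurs at C2 and C5 of the arene so that both methoxy groups stay on sp2 carbons, giving the 2,5-dihydro compound as an acid-sensitive bis(enol ether).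

Step 5
Reactants: 10 1,5-dimethoxycyclohexa-1,4-diene
Product: 11 1,3-dimethoxycyclohexa-1,3-diene
Conditions: KNH2 (0.2 equiv, from K and cat. Fe(NO3)3), liq. NH3, −33 °C; solid NH4Cl; pentane extraction; distillation under reduced pressure
Reagents that add atoms: none
Why: Base-catalysed prototropic conjugation of a 1,4-diene, in which removal of a doubly allylic proton from C6 of 10 gives a pentadienyl anion whose charge avoids the oxygen-bearing carbons and whose reprotonation at C2 gives the conjugated diene, expected to be favoured at equilibrium; any residual 10 in the distillate should feed into step 6 by conjugation at that temperature.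

Step 6
Reactants: 8 methyl 13-phenyltridec-2-ynoate; 11 1,3-dimethoxycyclohexa-1,3-diene
Product: 13 methyl 2,4-dimethoxy-6-(10-phenyldecyl)benzoate, via bicyclooctadiene cycloadduct 12 (not isolated)
Conditions: 11 (3 equiv), neat, sealed tube, Ar, 190 °C, 24–48 h; vent ethylene; chromatography
Reagents that add atoms: none
Why: The electron-rich bis(enol ether) diene 11 and the ester-activated alkyne 8 should combine in a thermal normal-electron-demand Diels–Alder reaction to give the bicyclo[2.2.2]octa-2,5-diene 12, which at the same temperature undergoes a retro-Diels–Alder reaction that expels the saturated two-carbon bridge as ethylene and leaves the benzene ring (Alder–Rickert reaction). The closest known reaction type is the Alder–Rickert synthesis of 6-alkyl-2,4-dimethoxybenzoates from dimethoxycyclohexadienes and alk-2-ynoates. The single new ring, the resorcinol benzene ring, is closed by concerted [4+2] cycloaddition (bonds C1–C6 and C2–C3 formed together from four diene carbons and two alkyne carbons), so no tet/trig/dig ring-closure-mode restriction applies. No stereocentre is carried forward, because the two bridgehead centres of 12 arise as a racemic pair fixed by the bicycle and are erased on aromatisation. The step needs regioselectivity, which the diene secures: its unsubstituted terminus is beta to one methoxy group and delta to the other, so it bears the largest HOMO coefficient and bonds to the chain-bearing beta carbon of the ynoate (largest LUMO coefficient), placing the ester carbon next to the methoxy-bearing terminus. Irreversible loss of gaseous ethylene and the gain of aromaticity should drive the sequence forward.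

Step 7
Reactants: 13 methyl 2,4-dimethoxy-6-(10-phenyldecyl)benzoate
Product: 15 2,4-dimethoxy-6-(10-phenyldecyl)benzoic acid, via potassium carboxylate 14 (not isolated)
Conditions: KOH (10 equiv), DMSO–H2O (4:1), 110 °C; then aq. HCl to pH 2, 0 °C
Reagents that add atoms: potassium hydroxide, [K+].[OH-]
Why: Saponification (acyl–oxygen cleavage) of a di-ortho-substituted benzoate, for which poorly solvated hydroxide in hot DMSO is used to overcome the shielding of the carbonyl, while the aryl methyl ethers and the hydrocarbon chain are inert to base.

Step 8
Reactants: 15 2,4-dimethoxy-6-(10-phenyldecyl)benzoic acid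
Product: 16 1,3-dimethoxy-5-(10-phenyldecyl)benzene (target)
Conditions: Ag2CO3 (10 mol %), AcOH (5 mol %), DMSO, 120 °C
Reagents that add atoms: none
Why: Silver-catalysed protodecarboxylation of an ortho-substituted benzoic acid, in which the silver carboxylate loses CO2 to an arylsilver species favoured by the ortho-methoxy and ortho-alkyl groups and is then protonated, leaving hydrogen at C2.

**Compound list**

1 | 1,10-dibromodecane | BrCCCCCCCCCCBr | starting material
2 | phenylmagnesium bromide | Br[Mg]c1ccccc1 | starting material
3 | (10-bromodecyl)benzene | BrCCCCCCCCCCc1ccccc1 | intermediate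
4 | lithium acetylide–ethylenediamine complex | [Li]C#C.NCCN | starting material
5 | 12-phenyldodec-1-yne | C#CCCCCCCCCCCc1ccccc1 | intermediate
6 | methyl chloroformate | COC(=O)Cl | starting material
7 | (12-phenyldodec-1-yn-1-yl)lithium | [Li]C#CCCCCCCCCCCc1ccccc1 | intermediate
8 | methyl 13-phenyltridec-2-ynoate | COC(=O)C#CCCCCCCCCCCc1ccccc1 | intermediate
9 | 1,3-dimethoxybenzene | COc1cccc(OC)c1 | starting material
10 | 1,5-dimethoxycyclohexa-1,4-diene | COC1=CCC=C(OC)C1 | intermediate
11 | 1,3-dimethoxycyclohexa-1,3-diene | COC1=CC(OC)=CCC1 | intermediate
12 | methyl 1,5-dimethoxy-3-(10-phenyldecyl)bicyclo[2.2.2]octa-2,5-diene-2-carboxylate, racemic (one enantiomer drawn) | COC(=O)C1=C(CCCCCCCCCCc3ccccc3)[C@@H]2CC[C@@]1(OC)C=C2OC | intermediate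
13 | methyl 2,4-dimethoxy-6-(10-phenyldecyl)benzoate | COC(=O)c1c(OC)cc(OC)cc1CCCCCCCCCCc1ccccc1 | intermediate
14 | potassium 2,4-dimethoxy-6-(10-phenyldecyl)benzoate | [K+].[O-]C(=O)c1c(OC)cc(OC)cc1CCCCCCCCCCc1ccccc1 | intermediate
15 | 2,4-dimethoxy-6-(10-phenyldecyl)benzoic acid | OC(=O)c1c(OC)cc(OC)cc1CCCCCCCCCCc1ccccc1 | intermediate
16 | 1,3-dimethoxy-5-(10-phenyldecyl)benzene | COc1cc(CCCCCCCCCCc2ccccc2)cc(OC)c1 | target

**Step count**

Total step count: 8. Longest linear sequence: 6 steps (steps 1, 2, 3, 6, 7, 8); the diene branch (steps 4, 5) joins at step 6.

**Steps most likely to fail**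

Step 6. At 190 °C the bis(enol ether) diene may be consumed by loss of methanol to an anisole or by dimerisation faster than it adds to the singly activated, beta-alkylated alkyne, and regiocontrol may erode at this temperature. The fallback gives up ring construction and joins the chain to a ready-made resorcinol ring. It sets out from 3, which is converted with Mg in THF into (10-phenyldecyl)magnesium bromide F1. Kumada–Corriu coupling of this with purchased 1-bromo-3,5-dimethoxybenzene, catalysed by NiCl2(dppp) (dppp = 1,3-bis(diphenylphosphino)propane) in refluxing THF–Et2O, should give the target directly, so the fallback comes back to the route at 16.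

Step 1. Over-arylation of the symmetrical dibromide to 1,10-diphenyldecane, Grignard homocoupling and an awkward separation from the excess dibromide may leave little pure monobromide. The fallback replaces statistical control by chemoselectivity. It sets out from 2, which is coupled under the same copper catalysis (Li2CuCl4, THF–NMP) with purchased 1-bromo-10-chlorodecane; the C–Br bond should react far faster than the C–Cl bond, giving (10-chlorodecyl)benzene F2. Displacement of the chloride with 4 in DMSO (rt → 40 °C) then gives the alkyne, so the fallback comes back to the route at 5.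

Step 7. Attack of hydroxide at a carbonyl flanked by two ortho substituents and deactivated by two donor groups may stall, and further forcing may begin to cleave the aryl methyl ethers. The fallback moves the cleavage away from the hindered carbonyl to a benzylic C–O bond. It sets out from 5, which is lithiated as in step 3 (via 7) and acylated with benzyl chloroformate to give benzyl 13-phenyltridec-2-ynoate F3. Heating this with 11 as in step 6 should give, through benzyl 1,5-dimethoxy-3-(10-phenyldecyl)bicyclo[2.2.2]octa-2,5-diene-2-carboxylate F4 (not isolated), benzyl 2,4-dimethoxy-6-(10-phenyldecyl)benzoate F5. Hydrogenolysis (H2, 1 atm, Pd/C, palladium metal on carbon, EtOAc, rt) then releases the acid, so the fallback comes back to the route at 15.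

**Further compounds**

F1 | step 6 | (10-phenyldecyl)magnesium bromide | Br[Mg]CCCCCCCCCCc1ccccc1
F2 | step 1 | (10-chlorodecyl)benzene | ClCCCCCCCCCCc1ccccc1
F3 | step 7 | benzyl 13-phenyltridec-2-ynoate | O=C(OCc1ccccc1)C#CCCCCCCCCCCc1ccccc1
F4 | step 7 | benzyl 1,5-dimethoxy-3-(10-phenyldecyl)bicyclo[2.2.2]octa-2,5-diene-2-carboxylate, racemic (one enantiomer drawn) | O=C(OCc4ccccc4)C1=C(CCCCCCCCCCc3ccccc3)[C@@H]2CC[C@@]1(OC)C=C2OC
F5 | step 7 | benzyl 2,4-dimethoxy-6-(10-phenyldecyl)benzoate | O=C(OCc1ccccc1)c1c(OC)cc(OC)cc1CCCCCCCCCCc1ccccc1
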